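**Plan**

- Retrosynthesis: the four halogen bonds outside the ring-forming event are cut first (CH2–Br, vinyl C–Cl, tertiary C–Cl via a spiro-epoxide, secondary C–Br via a carbinol). The cyclohexane is then cut between the CHBr carbon and the ring CH2 that lies next to CHCl, and the chain is cut at the quaternary carbon.
- Enabling feature: the ring edge CH(Br)–CH2–CH(Cl), with the CHCl carbon on the all-carbon quaternary centre, is a 1,3-chlorohydrin. It maps onto an aldehyde carbon and the terminal carbon of a vinyl group that has no allylic hydrogen, so capture of the developing cation by chloride is the only outcome.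
- Forward: an allyl–allyl coupling builds the acyclic C9 chain with the quaternary centre, and dihydroxylation/oxidation gives an α-keto aldehyde. The only ring is closed by a silyl chloride-mediated chloro-Prins cyclisation. The ketone then becomes an exocyclic alkene and a spiro-epoxide, and the halogens follow in the order secondary Br, tertiary Cl, vinyl Cl, primary Br.
- Stereochemistry: the quaternary centre comes from the chiral palladium catalyst. The CHCl and carbinol centres come from the chair transition state of the ring closure (slim ethynyl group axial, anti addition, dipole-opposed carbonyls). C–Br comes from SN2 inversion, the tertiary C–Cl from hydroxyl-directed epoxidation and invertive opening, and the E-chloroalkene from syn hydrozirconation.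

Key step: step 5

Assumption: in step 2 the bisphosphine antipode that gives the (S)-diene is used; the sense of induction would have to be confirmed.

**Step 1**
Reactants: 1 (2E)-3-methylpent-2-en-4-yn-1-ol
Product: 2 (3E)-5-chloro-3-methylpent-3-en-1-yne
Conditions: PPh3, NCS, CH2Cl2, −20 °C → rt
Reagents that add atoms: N-chlorosuccinimide, ClN1C(=O)CCC1=O
Why: Appel-type chlorination of a primary allylic alcohol runs by SN2 displacement of the alkoxyphosphonium ion, so no allylic transposition is expected and the E geometry is kept.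

**Step 2**
Reactants: 2 (3E)-5-chloro-3-methylpent-3-en-1-yne; 3 allylboronic acid pinacol ester
Product: 4 (3S)-3-ethynyl-3-methylhexa-1,5-diene
Conditions: Pd2(dba)3 (2.5 mol %), the appropriate enantiomer of MeO-furyl-BIPHEP (6 mol %), CsF, THF, 60 °C
Reagents that add atoms: none
Why: Branch-selective palladium-catalysed allyl–allyl cross-coupling (3,3'-reductive elimination from the bis(allyl)palladium complex) joins the allyl group to the substituted terminus and should set the quaternary centre under control of the chiral bisphosphine.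

**Step 3**
Reactants: 4 (3S)-3-ethynyl-3-methylhexa-1,5-diene
Product: 5 (4S)-4-ethynyl-4-methylhex-5-ene-1,2-diol (both epimers at C2)
Conditions: OsO4 (1 mol %), NMO (1.0 equiv), acetone/H2O, 0 °C
Reagents that add atoms: N-methylmorpholine N-oxide, C[N+]1([O-])CCOCC1; water, O
Why: Upjohn dihydroxylation should take the unhindered allyl alkene faster than the vinyl group on the quaternary carbon (neopentyl-type, inductively deactivated) and leave the alkyne; the new carbinol centre is not controlled because step 4 erases it.

**Step 4**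
Reactants: 5 (4S)-4-ethynyl-4-methylhex-5-ene-1,2-diol
Product: 6 (4S)-4-ethynyl-4-methyl-2-oxohex-5-enal
Conditions: (COCl)2, DMSO, CH2Cl2, −78 °C; Et3N, −78 → 0 °C; used at once
Reagents that add atoms: none
Why: Double Swern oxidation of the 1,2-diol should give the α-keto aldehyde without C–C cleavage, and the quaternary centre cannot epimerise.

**Step 5**
Reactants: 6 (4S)-4-ethynyl-4-methyl-2-oxohex-5-enal
Product: 7 (2R,4R,5R)-4-chloro-5-ethynyl-5-methyl-2-[(trimethylsilyl)oxy]cyclohexan-1-one
Conditions: Me3SiCl (2.0 equiv), InCl3 (10 mol %), CH2Cl2, −60 → −30 °C; non-aqueous work-up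
Reagents that add atoms: chlorotrimethylsilane, C[Si](C)(C)Cl
Why: Me3SiCl activated by InCl3 silylates the aldehyde oxygen of the 1,2-dicarbonyl unit, the terminal carbon of the vinyl group attacks the silyloxocarbenium carbon, and the charge developing on the internal alkene carbon is taken up by chloride (InCl4−/Me3SiCl) as the C–C bond forms, so no free secondary cation next to the quaternary carbon has to survive. The closest known reaction type is the Lewis acid or halosilane-mediated halo-Prins (chloride-terminated carbonyl–alkene) cyclisation of 5-hexenals to 3-chlorocyclohexanols. The cyclohexane closes through a chair in the 6-endo-trig mode with respect to the alkene (exo with respect to the carbonyl). The chlorine-bearing centre is controlled by the quaternary carbon, which should place the slim ethynyl group (A value about 0.4) axial and the methyl group (about 1.7) equatorial, together with anti addition across the alkene, which leaves chlorine equatorial and cis to ethynyl; the silyloxy centre is controlled by the monodentate, dipole-opposed arrangement of the silyloxocarbenium and the neighbouring ketone, which should place oxygen axial and trans to chlorine. The step needs chemoselectivity for the vinyl group over the ethynyl group and over an ene pathway: the alkyne would have to pass through a vinyl cation, and the vinyl group on the quaternary carbon has no allylic hydrogen, so chloride capture is the only exit.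

**Step 6**
Reactants: 7 (2R,4R,5R)-4-chloro-5-ethynyl-5-methyl-2-[(trimethylsilyl)oxy]cyclohexan-1-one
Product: 9 (1R,4R,5R)-5-chloro-4-ethynyl-4-methyl-2-methylidenecyclohexan-1-ol, via trimethylsilyl ether 8 (not isolated)
Conditions: Ph3PCH3Br, KOtBu, THF, 0 °C; then 1 M HCl, THF, 0 °C
Reagents that add atoms: methyltriphenylphosphonium bromide (as its ylide), C[P+](c1ccccc1)(c1ccccc1)c1ccccc1.[Br-]
Why: Wittig methylenation of the α-silyloxy ketone, in which the silyl ether keeps the γ-chloro alkoxide (which could fragment in the Grob sense) from forming, is followed by acid hydrolysis of the silyl ether; no stereocentre is touched.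

**Step 7**
Reactants: 9 (1R,4R,5R)-5-chloro-4-ethynyl-4-methyl-2-methylidenecyclohexan-1-ol
Product: 10 (3R,4R,6R,7R)-6-chloro-7-ethynyl-7-methyl-1-oxaspiro[2.5]octan-4-ol
Conditions: VO(acac)2 (5 mol %), t-BuOOH, CH2Cl2, 0 °C → rt
Reagents that add atoms: tert-butyl hydroperoxide, CC(C)(C)OO
Why: Hydroxyl-directed vanadium-catalysed epoxidation should deliver oxygen to the alkene face syn to the axial allylic hydroxyl, which sets the spiro carbon with oxygen cis to the hydroxyl.

**Step 8**
Reactants: 10 (3R,4R,6R,7R)-6-chloro-7-ethynyl-7-methyl-1-oxaspiro[2.5]octan-4-ol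
Product: 12 (3R,4S,6R,7R)-4-bromo-6-chloro-7-ethynyl-7-methyl-1-oxaspiro[2.5]octane, via triflate 11 (not isolated)
Conditions: Tf2O, 2,6-lutidine, CH2Cl2, −40 °C; then Bu4NBr, −40 → 0 °C
Reagents that add atoms: tetrabutylammonium bromide, CCCC[N+](CCCC)(CCCC)CCCC.[Br-]
Why: SN2 displacement of the secondary triflate by bromide with inversion should place bromine equatorial and cis to the ring chlorine; the adjacent epoxide rules out an SN2' path and its oxygen is gauche to the leaving group, so it cannot participate.

**Step 9**
Reactants: 12 (3R,4S,6R,7R)-4-bromo-6-chloro-7-ethynyl-7-methyl-1-oxaspiro[2.5]octane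
Product: 13 [(1S,2S,4R,5R)-2-bromo-1,4-dichloro-5-ethynyl-5-methylcyclohexyl]methanol
Conditions: TiCl4, CH2Cl2, −78 °C; then H2O
Reagents that add atoms: titanium tetrachloride, Cl[Ti](Cl)(Cl)Cl
Why: Lewis acid-mediated opening of the 2,2-disubstituted epoxide by chloride at the tertiary carbon with inversion (borderline SN2) should put chlorine axial and cis to bromine and free the CH2OH group; the equatorial C–Br bond is not antiperiplanar to the breaking C–O bond, so bromine cannot bridge, and the axial ethynyl group leaves the approach open.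

**Step 10**
Reactants: 13 [(1S,2S,4R,5R)-2-bromo-1,4-dichloro-5-ethynyl-5-methylcyclohexyl]methanol
Product: 15 [(1S,2S,4R,5R)-2-bromo-1,4-dichloro-5-[(E)-2-chloroethenyl]-5-methylcyclohexyl]methanol, via alkenylzirconocene 14 (not isolated)
Conditions: Cp2Zr(H)Cl (2.3 equiv), THF, rt; then NCS, 0 °C; 1 M HCl work-up
Reagents that add atoms: N-chlorosuccinimide, ClN1C(=O)CCC1=O
Why: Hydrozirconation of the terminal alkyne (syn, zirconium on the terminal carbon) and chlorination of the C–Zr bond with retention should give the E-chloroalkene; one equivalent of the hydride is consumed by the hydroxyl group.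

**Step 11**
Reactants: 15 [(1S,2S,4R,5R)-2-bromo-1,4-dichloro-5-[(E)-2-chloroethenyl]-5-methylcyclohexyl]methanol
Product: 17 (1S,2S,4R,5R)-2-bromo-1-(bromomethyl)-1,4-dichloro-5-[(E)-2-chloroethenyl]-5-methylcyclohexane, via triflate 16 (not isolated)
Conditions: Tf2O, 2,6-lutidine, CH2Cl2, −78 °C; then Bu4NBr, −78 °C → rt
Reagents that add atoms: tetrabutylammonium bromide, CCCC[N+](CCCC)(CCCC)CCCC.[Br-]
Why: Triflation and SN2 displacement by bromide at the primary (neopentyl-type) carbon should finish the bromomethyl group without touching a stereocentre.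

**Compound list**

1 | (2E)-3-methylpent-2-en-4-yn-1-ol | OC/C=C(\C)C#C | starting material
2 | (3E)-5-chloro-3-methylpent-3-en-1-yne | ClC/C=C(\C)C#C | intermediate
3 | allylboronic acid pinacol ester (2-allyl-4,4,5,5-tetramethyl-1,3,2-dioxaborolane) | C=CCB1OC(C)(C)C(C)(C)O1 | starting material
4 | (3S)-3-ethynyl-3-methylhexa-1,5-diene | C[C@](C=C)(C#C)CC=C | intermediate
5 | (4S)-4-ethynyl-4-methylhex-5-ene-1,2-diol (both epimers at C2) | C[C@](C=C)(C#C)CC(O)CO | intermediate
6 | (4S)-4-ethynyl-4-methyl-2-oxohex-5-enal | C[C@](C=C)(C#C)CC(=O)C=O | intermediate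
7 | (2R,4R,5R)-4-chloro-5-ethynyl-5-methyl-2-[(trimethylsilyl)oxy]cyclohexan-1-one (OSiMe3 trans to Cl, Cl cis to ethynyl) | C[C@]1(C#C)CC(=O)[C@H](O[Si](C)(C)C)C[C@H]1Cl | intermediate
8 | {[(1R,4R,5R)-5-chloro-4-ethynyl-4-methyl-2-methylidenecyclohexyl]oxy}trimethylsilane | C[C@]1(C#C)CC(=C)[C@H](O[Si](C)(C)C)C[C@H]1Cl | intermediate (not isolated)
9 | (1R,4R,5R)-5-chloro-4-ethynyl-4-methyl-2-methylidenecyclohexan-1-ol | C[C@]1(C#C)CC(=C)[C@H](O)C[C@H]1Cl | intermediate
10 | (3R,4R,6R,7R)-6-chloro-7-ethynyl-7-methyl-1-oxaspiro[2.5]octan-4-ol (epoxide O cis to OH) | C[C@]1(C#C)C[C@@]2(CO2)[C@H](O)C[C@H]1Cl | intermediate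
11 | (3R,4R,6R,7R)-6-chloro-7-ethynyl-7-methyl-1-oxaspiro[2.5]octan-4-yl trifluoromethanesulfonate | C[C@]1(C#C)C[C@@]2(CO2)[C@H](OS(=O)(=O)C(F)(F)F)C[C@H]1Cl | intermediate (not isolated)
12 | (3R,4S,6R,7R)-4-bromo-6-chloro-7-ethynyl-7-methyl-1-oxaspiro[2.5]octane (Br trans to epoxide O, cis to Cl) | C[C@]1(C#C)C[C@@]2(CO2)[C@@H](Br)C[C@H]1Cl | intermediate
13 | [(1S,2S,4R,5R)-2-bromo-1,4-dichloro-5-ethynyl-5-methylcyclohexyl]methanol | C[C@]1(C#C)C[C@](Cl)(CO)[C@@H](Br)C[C@H]1Cl | intermediate
14 | E-alkenylzirconocene chloride of 13, hydroxyl as its zirconocene alkoxide | C[C@]1(/C=C/[Zr](Cl)(C2C=CC=C2)C2C=CC=C2)C[C@](Cl)(CO[Zr](Cl)(C2C=CC=C2)C2C=CC=C2)[C@@H](Br)C[C@H]1Cl | intermediate (not isolated)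
15 | [(1S,2S,4R,5R)-2-bromo-1,4-dichloro-5-[(E)-2-chloroethenyl]-5-methylcyclohexyl]methanol | C[C@]1(/C=C/Cl)C[C@](Cl)(CO)[C@@H](Br)C[C@H]1Cl | intermediate
16 | [(1S,2S,4R,5R)-2-bromo-1,4-dichloro-5-[(E)-2-chloroethenyl]-5-methylcyclohexyl]methyl trifluoromethanesulfonate | C[C@]1(/C=C/Cl)C[C@](Cl)(COS(=O)(=O)C(F)(F)F)[C@@H](Br)C[C@H]1Cl | intermediate (not isolated)
17 | (1S,2S,4R,5R)-2-bromo-1-(bromomethyl)-1,4-dichloro-5-[(E)-2-chloroethenyl]-5-methylcyclohexane | C[C@]1(/C=C/Cl)C[C@](Cl)(CBr)[C@@H](Br)C[C@H]1Cl | target

Total step count: 11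
Longest linear sequence: 11 steps (from 1)

**Steps most likely to fail**

Step 5. Chelation of both carbonyl oxygens by the Lewis acid, or delivery of chloride on the face of the oxygen, would turn the ring closure towards the cis-1,3-chlorohydrin; a 1,2-shift in the developing cation next to the quaternary carbon is a second hazard. The fallback sets out from 6 and accepts the chelated course. Chelation-controlled chloro-Prins cyclisation with TiCl4 (CH2Cl2, −78 °C) should give (2S,4R,5R)-4-chloro-5-ethynyl-2-hydroxy-5-methylcyclohexan-1-one F1, with the hydroxyl equatorial and cis to chlorine. Mitsunobu esterification with chloroacetic acid (PPh3, DIAD) inverts the carbinol to (1R,4R,5R)-5-chloro-4-ethynyl-4-methyl-2-oxocyclohexyl 2-chloroacetate F2. Thiourea with NaHCO3 removes the chloroacetyl group without forming an alkoxide and gives (2R,4R,5R)-4-chloro-5-ethynyl-2-hydroxy-5-methylcyclohexan-1-one F3. Silylation (Me3SiCl, imidazole) comes back to the route at 7.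

Step 9. Chloride may attack the unhindered primary carbon of the epoxide, or ionisation may be followed by a 1,2-alkyl shift with ring enlargement. The fallback sets out from 9 and makes the tertiary chloride by alkene bromochlorination instead. Invertive bromination of the allylic alcohol (PPh3, CBr4, CH2Cl2, −30 °C) gives (1R,2R,5S)-5-bromo-1-chloro-2-ethynyl-2-methyl-4-methylidenecyclohexane F4, which is used at once because allylic bromides transpose. Markovnikov anti bromochlorination of the exocyclic alkene (Bu4NBrCl2, CH2Cl2, −78 °C; axial attack of chloride on the tertiary carbon past the small axial ethynyl group) gives (1S,2S,4R,5R)-2-bromo-1-(bromomethyl)-1,4-dichloro-5-ethynyl-5-methylcyclohexane F5. Hydrozirconation (Cp2Zr(H)Cl) to the E-alkenylzirconocene chloride F6 and chlorination with NCS come back to the route at 17.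

Step 2. Reductive elimination through the alkyne terminus of the palladium allyl (vinylallene formation), reaction of the terminal alkyne C–H bond, or weak enantiofacial control may spoil the coupling. The fallback sets out from 1 and forms the same bond by a sigmatropic route. Rhodium-catalysed O–H insertion (Rh2(OAc)4, methyl 2-diazo-2-(dimethoxyphosphoryl)acetate) gives methyl 2-(dimethoxyphosphoryl)-2-{[(2E)-3-methylpent-2-en-4-yn-1-yl]oxy}acetate F7. Horner–Wadsworth–Emmons reaction with formaldehyde (K2CO3, aqueous CH2O) gives methyl 2-{[(2E)-3-methylpent-2-en-4-yn-1-yl]oxy}prop-2-enoate F8. Enantioselective Claisen rearrangement of this 2-alkoxycarbonyl allyl vinyl ether, catalysed by the chiral Lewis acid [Cu((R,R)-tBu-box)(H2O)2](SbF6)2 (antipode chosen for the S product), gives methyl (4S)-4-ethynyl-4-methyl-2-oxohex-5-enoate F9. Reduction with LiAlH4 comes back to the route at 5.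

**Further compounds**

F1 | step 5 | (2S,4R,5R)-4-chloro-5-ethynyl-2-hydroxy-5-methylcyclohexan-1-one | C[C@]1(C#C)CC(=O)[C@@H](O)C[C@H]1Cl
F2 | step 5 | (1R,4R,5R)-5-chloro-4-ethynyl-4-methyl-2-oxocyclohexyl 2-chloroacetate | C[C@]1(C#C)CC(=O)[C@H](OC(=O)CCl)C[C@H]1Cl
F3 | step 5 | (2R,4R,5R)-4-chloro-5-ethynyl-2-hydroxy-5-methylcyclohexan-1-one | C[C@]1(C#C)CC(=O)[C@H](O)C[C@H]1Cl
F4 | step 9 | (1R,2R,5S)-5-bromo-1-chloro-2-ethynyl-2-methyl-4-methylidenecyclohexane | C[C@]1(C#C)CC(=C)[C@@H](Br)C[C@H]1Cl
F5 | step 9 | (1S,2S,4R,5R)-2-bromo-1-(bromomethyl)-1,4-dichloro-5-ethynyl-5-methylcyclohexane | C[C@]1(C#C)C[C@](Cl)(CBr)[C@@H](Br)C[C@H]1Cl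
F6 | step 9 | E-alkenylzirconocene chloride of F5 | C[C@]1(/C=C/[Zr](Cl)(C2C=CC=C2)C2C=CC=C2)C[C@](Cl)(CBr)[C@@H](Br)C[C@H]1Cl
F7 | step 2 | methyl 2-(dimethoxyphosphoryl)-2-{[(2E)-3-methylpent-2-en-4-yn-1-yl]oxy}acetate | COC(=O)C(OC/C=C(\C)C#C)P(=O)(OC)OC
F8 | step 2 | methyl 2-{[(2E)-3-methylpent-2-en-4-yn-1-yl]oxy}prop-2-enoate | C=C(OC/C=C(\C)C#C)C(=O)OC
F9 | step 2 | methyl (4S)-4-ethynyl-4-methyl-2-oxohex-5-enoate | C[C@](C=C)(C#C)CC(=O)C(=O)OC
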